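At early times the starting complex meets incoming ligand at its charge, and with the concentrations as charged the forward rate of the first exchange alone gives a half-life of 23 s, shorter than the 80 s asked about.

starting complex 0.072 M; incoming ligand 2.50 equiv; scavenger 0.800 equiv; time 80 s

* part of the starting complex that has reacted at 80 s
* share of the unused incoming ligand that is free and not bound as idle adduct, at 80 s

- for leaving ligand the idle adduct is counted in
- run time (flask): 80 s

    starting complex + incoming ligand ⇌ leaving ligand + complex with one exchanged (K1 = 1.2, k1 = 0.168 M⁻¹ s⁻¹)
    complex with one exchanged + incoming ligand ⇌ leaving ligand + complex with two exchanged (K2 = 2.27, k2 = 0.115 M⁻¹ s⁻¹)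
    leaving ligand + incoming ligand ⇌ idle adduct, settled at all times (K3 = 150 M⁻¹)
    scavenger + leaving ligand → scavenged by-product (k4 = 22.8 M⁻¹ s⁻¹)
    leaving ligand → by-product carried off (k5 = 0.465 s⁻¹)

1. The charge clock is 0.968: the rate constant of the first exchange times the charge of starting complex times the time. If e is a steady level of free incoming ligand in equivalents, the fraction of starting complex left is exp(−clock × e), with the way back neglected.

2. First extreme: the ligand stays at its charge, e = 2.50 equiv, so c = 91.1%.

3. Second extreme: two ligands per complex are spent at once, e = 0.500, so c = 38.4%.

4. The flask starts at the first extreme and sinks toward the second, so c lies between them. The second exchange is slower than the first, so this reckoning commits to one ligand spent per complex: e = 1.50, c = 76.6%.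

5. The free share fr is the reciprocal of one plus 150 M⁻¹ times the free leaving ligand. The hand reckoning stops there, without that level.

The forecast gives c = 79% (74% to 84%) and fr = 88% (85% to 91%), holding that “the back reactions stay negligible”.

The simulation gives c = 78.8% and fr = 89.4%.

Both values lie inside the forecast's ranges. The undoing of the first exchange barely matters here, so the clock turns this flask's c into a level e = 1.60. The neighbouring flask holds 0.12 M of starting complex at the same equivalents. Its clock reads 1.61, and one ligand spent per complex gives c = 91.1%. That flask reaches 87.8%, and its free share fr is 81.0%.

The constants are made up; the result is computed.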